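Sub is the monomer here, and the earlier runs report how much of it has become Sub2 at two charges of Tsp3.

| flask | Sub | Tsp3 | Tsp | remark | time |
|---|---|---|---|---|---|
| grey | 0.50 M | 3.2 mM | 6.4 mol% | run made earlier |  |
| red | 0.50 M | 14 mM | 6.4 mol% | run made earlier |  |
| west | 0.50 M | 5.00 mM | 6.4 mol% |  | 2.5 d |
| north | 0.50 M | 20.0 mM | 6.4 mol% |  | 2.5 d |

| run | time / d | Sub2 / % |
|---|---|---|
| grey | 0.333 | 12 |
| grey | 0.625 | 15 |
| grey | 1.04 | 20 |
| grey | 1.25 | 23 |
| grey | 1.67 | 27 |
| grey | 2.00 | 31 |
| grey | 2.50 | 33 |
| red | 0.333 | 6 |
| red | 0.625 | 15 |
| red | 1.04 | 18 |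
| red | 1.25 | 20 |
| red | 1.67 | 22 |
| red | 2.00 | 25 |
| red | 2.50 | 27 |

(scatter of a reading: 1.5 percentage points)

- the average divides the monomer in chains by the number of chains begun, living and dead together
- the earlier runs do not show the number of chains; that part of a forecast is a guess

* which of the two ends with the longer chains by the average number of monomer units in a chain (chains begun, living or dead) ("neither" if they lie within 10 %) (west / north / neither)
* average number of monomer units in a chain (chains begun, living or dead) at the end, west
* average number of monomer units in a chain (chains begun, living or dead) at the end, north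

My reckoning starts from a guess: each Tsp begins one chain, so the 32.0 mM of Tsp charged in west and north counts the chains. A rate constant multiplies concentrations, so at a given [Sub] Sub2 should grow in proportion to the active ends. Suppose each Tsp3 quickly caps one end for good. Tsp3 is then the limiting reagent of the capping in north, where it is less than the Tsp. Capped chains still count as begun, so in this reckoning Tsp3 does not enter the denominator of the length and acts on the growth.

Taking the capping as finished by 1.04 d, growth goes with the free starter, 12.0 mM in north as the Tsp charge less the Tsp3 charge. The same subtraction gives 27.0 mM in west, 28.8 mM in grey and 18.0 mM in red.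

From 1.04 d to 2.50 d, grey gains 13 percentage points and red 9 points. That is a ratio of 1.44 as read, against 1.60 for the free starter, and with a scatter of 1.5 points per reading the two are compatible.

Pooling both runs, I estimate for the same interval a gain of 13 points in west and 5.6 points in north. Added to the readings at 1.04 d of the runs nearest in Tsp3, grey for west and red for north, these make about 32.7 % and 23.6 % of Sub2 at 2.5 d. Dividing the reacted Sub by the Tsp charge gives about 5.11 units for west and 3.69 for north.

The forecast also supposes that “Tsp starts the chains” and names west, with 5 units for west (range 3.5 to 12) and 4 for north (range 2.3 to 8). For north it stands above my figure.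

West ends at 5.21 units and north at 3.40, so west has the longer chains.

    Sub + Tsp2 → Sub2 + Tsp2, rate k1*[Tsp2]*[Sub] (k = 0.270 M⁻¹ h⁻¹)
    Tsp2 + Tsp3 → Tsp2.Tsp3 (k = 6.40 M⁻¹ h⁻¹)
    Sub + Tsp → Tsp2 + Sub2 (k = 1.00 M⁻¹ h⁻¹)
    Tsp2 → Zet (k = 0.00840 h⁻¹)

At 2.50 d, north holds 19.7 mM of Tsp2.Tsp3, while Tsp2 and Zet together hold 12.3 mM, beside a free starter of 12.0 mM. A neighbouring flask, north with 26 mol% of Tsp, has a free starter of 110 mM, and its Tsp2 and Zet together hold 110 mM. Its Sub2 reaches 81.2 %, yet over a Tsp charge of 130 mM its chains average 3.12 units.

The earlier runs and the new flask are simulated for an exercise, and the scatter is random.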